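Numbering (halimane): ring A = C1–C2–C3–C4–C5–C10, ring B = C5–C6–C7–C8–C9–C10. C4 carries C18H3 and C19H2OAc, C8 carries C17H3, and C9 carries C20H3 and the C11–C16 chain.
Late stage: the C3 ketone and the C6/C7 diosphenol come from the C3 and C7 carbinols in one double oxidation. C5=C10 comes from a C5=C6 enol silane (Saegusa–Ito). The chain is joined at C12–C13 by B-alkyl Suzuki coupling after methylenation of a C11 aldehyde.
Key disconnection: ring B is closed by a catalytic enantioselective Diels–Alder union (bonds C7–C8 and C9–C10) of a ring-A 2-silyloxydiene (C7=C6(OSi)–C5=C10) with tiglaldehyde (C8=C9 plus C17, C20, C11).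
Enabling feature: the ring-fusion alkene C5=C10 conjugated to the C6 carbonyl of ring B is, at the enol level (C5=C6–O), a cyclohexene retron. C8 and C10 end up sp2, so of the three centres made only quaternary C9 persists, and it depends on the enal face alone.
Ring A is bought as 2-methylcyclohexane-1,3-dione, whose carbonyls are C3 and C5 flanking C4. Hydroxymethylation and CBS desymmetrisation set C4. Ring order: A, then B.

Key step: step 8

Remark: C7, C8 and C10 in the intermediates are drawn as the expected major isomers. All three become sp2 before the end, so their configuration has no bearing on the target.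

Step 1
Reactants: 1 2-methylcyclohexane-1,3-dione
Product: 2 2-(hydroxymethyl)-2-methylcyclohexane-1,3-dione
Conditions: 37% aq. HCHO, H2O–THF, rt
Reagents that add atoms: formaldehyde C=O
Why: Aldol-type hydroxymethylation in which the acidic 2-alkyl-1,3-dione adds through its enol carbon (future C4) to formaldehyde without added base, which should limit retro-aldol and retro-Claisen cleavage; the new quaternary carbon is still prochiral because C3 and C5 are equivalent.

Step 2
Reactants: 2 2-(hydroxymethyl)-2-methylcyclohexane-1,3-dione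
Product: 3 2-[(tert-butyldimethylsilyloxy)methyl]-2-methylcyclohexane-1,3-dione
Conditions: TBSOTf, 2,6-lutidine, CH2Cl2, −78 °C
Reagents that add atoms: tert-butyldimethylsilyl triflate CC(C)(C)[Si](C)(C)OS(=O)(=O)C(F)(F)F
Why: Silyl ether formation with the very reactive silyl triflate and a hindered weak base at low temperature should trap the primary alcohol faster than base-induced retro-aldol loss of formaldehyde can occur.

Step 3
Reactants: 3 2-[(tert-butyldimethylsilyloxy)methyl]-2-methylcyclohexane-1,3-dione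
Product: 4 (2S,3S)-2-[(tert-butyldimethylsilyloxy)methyl]-3-hydroxy-2-methylcyclohexan-1-one (OH cis to CH2OTBS)
Conditions: (R)-2-methyl-CBS-oxazaborolidine (20 mol %), catecholborane, toluene, −78 → −40 °C; aq. work-up
Reagents that add atoms: none
Why: Corey–Bakshi–Shibata reduction used as desymmetrisation of a 2,2-disubstituted cyclic 1,3-dione: with the quaternary side as the large group the (R)-catalyst should give the (S)-carbinol, and of the two enantiotopic carbonyls the one that can be attacked anti to the bulky CH2OTBS group should react, which fixes C4 as S, while the single hydride of catecholborane should limit diol formation.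

Step 4
Reactants: 4 (2S,3S)-hydroxy ketone
Product: 5 (2S,3S)-2-[(tert-butyldimethylsilyloxy)methyl]-2-methyl-3-(triethylsilyloxy)cyclohexan-1-one
Conditions: TESOTf, 2,6-lutidine, CH2Cl2, −78 → 0 °C
Reagents that add atoms: triethylsilyl triflate CC[Si](CC)(CC)OS(=O)(=O)C(F)(F)F
Why: Standard silylation of a hindered secondary alcohol that carries the future C3 ketone at the alcohol level; TES is chosen because it leaves later together with the primary TBS group under mild acid.

Step 5
Reactants: 5 (2S,3S)-bis-silyl ether ketone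
Product: 7 (5S,6S)-6-[(tert-butyldimethylsilyloxy)methyl]-6-methyl-5-(triethylsilyloxy)cyclohex-1-en-1-yl triflate, via potassium enolate 6 (not isolated)
Conditions: KHMDS, THF, −78 °C; then PhNTf2, −78 → 0 °C
Reagents that add atoms: N-phenylbis(trifluoromethanesulfonimide) O=S(=O)(N(c1ccccc1)S(=O)(=O)C(F)(F)F)C(F)(F)F
Why: Enolate O-triflation; C4 is quaternary, so the C5 ketone can enolise only toward C10 and a single enol triflate should form.

Step 6
Reactants: 7 enol triflate
Product: 9 1-[(5S,6S)-6-[(tert-butyldimethylsilyloxy)methyl]-6-methyl-5-(triethylsilyloxy)cyclohex-1-en-1-yl]ethan-1-one, via 2-ethoxydiene 8 (not isolated)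
Conditions: tributyl(1-ethoxyvinyl)stannane, Pd(PPh3)4 (5 mol %), LiCl, THF, 65 °C; then 1 M aq. HCl, THF, 0 °C, brief
Reagents that add atoms: tributyl(1-ethoxyvinyl)stannane CCCC[Sn](CCCC)(CCCC)C(=C)OCC; water O
Why: Stille coupling of an enol triflate with an α-alkoxyvinylstannane (LiCl-promoted) installs C6 and C7, and the enol ether hydrolyses far faster than the silyl ethers to give the methyl enone.

Step 7
Reactants: 9 methyl enone
Product: 10 ring-A 2-silyloxydiene: 1-[1-(tert-butyldimethylsilyloxy)vinyl]cyclohexene with the (5S,6S) substituents of 9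
Conditions: TBSOTf, Et3N, CH2Cl2, 0 °C
Reagents that add atoms: tert-butyldimethylsilyl triflate CC(C)(C)[Si](C)(C)OS(=O)(=O)C(F)(F)F
Why: Soft enolisation (silyl triflate/amine) of a 1-acetylcyclohexene takes place at the methyl group (C7) and should give the cross-conjugated 2-silyloxydiene.

Step 8
Reactants: 10 ring-A 2-silyloxydiene; 11 (E)-2-methylbut-2-enal (tiglaldehyde)
Product: 12 bicyclic aldehyde (3S,4S,8S,9R,10S): C5=C6 enol silane; C9 bears CH3 and CHO; C8–CH3 cis to C9–CH3; C10–H cis to C9–CH3
Conditions: (R)-o-tolyl-oxazaborolidine from (R)-α,α-diphenylprolinol (20 mol %), Tf2NH (18 mol %), CH2Cl2, −78 → −40 °C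
Reagents that add atoms: none
Why: The protonated oxazaborolidine binds the formyl oxygen of s-trans 11 (B–O coordination plus formyl C–H···O contact) and lowers its LUMO, so that a concerted but asynchronous normal-demand Diels–Alder reaction with 10 should take place, the closest known type being cationic-oxazaborolidine-catalysed cycloadditions of 2-silyloxy-1,3-dienes and of semicyclic 1-vinylcyclohexene dienes with α-methyl enals. Ring B (C5–C10) is closed by an intermolecular suprafacial/suprafacial [4+2] closure that makes C7–C8 and the hindered C9–C10 bond at once and leaves the new π bond as the C5=C6 enol silane. Regiochemistry: the C6 silyloxy group and the C1 alkyl residue on C10 both raise the HOMO coefficient at C7, which therefore bonds to the β-carbon C8, so that the α-carbon C9 ends up on C10. C9, the only new stereocentre that survives, is fixed by the catalyst: the aryl group of the (R)-catalyst covers the Cα-Re face of 11 and the diene adds to the Cα-Si face, whatever the endo/exo mode. C8 follows from the E geometry of 11 and C10 from the expected formyl-endo approach to the diene face that carries the C4 methyl group and lies opposite the C19 and C3 silyloxy groups (matched with the catalyst); both centres are erased in steps 13 and 17. The step needs cycloaddition to win over Mukaiyama aldol or Michael addition of the enol silane, which the low temperature, the robust TBS group and a semicyclic diene whose only terminal substituent (C1 on C10) is an outside one should secure.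

Step 9
Reactants: 12 bicyclic aldehyde
Product: 13 C9-vinyl compound (C11=C12H2; other centres as in 12)
Conditions: MePPh3Br, KHMDS, THF, 0 °C → rt
Reagents that add atoms: methyltriphenylphosphonium bromide C[P+](c1ccccc1)(c1ccccc1)c1ccccc1.[Br-]
Why: Wittig methylenation of a non-enolisable neopentyl aldehyde, so C9 cannot epimerise and the enol silane and silyl ethers are inert to the ylide.

Step 10
Reactants: 14 but-2-yn-1-ol
Product: 15 (but-2-yn-1-yloxy)(tert-butyl)diphenylsilane
Conditions: TBDPSCl, imidazole, CH2Cl2, rt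
Reagents that add atoms: tert-butyldiphenylsilyl chloride CC(C)(C)[Si](Cl)(c1ccccc1)c1ccccc1
Why: Standard silylation; TBDPS is chosen because it outlasts the acid step that removes TES and TBS later.

Step 11
Reactants: 15 TBDPS ether of but-2-yn-1-ol
Product: 17 (E)-tert-butyl[(3-iodobut-2-en-1-yl)oxy]diphenylsilane, via alkenylzirconocene 16 (not isolated)
Conditions: Cp2Zr(H)Cl (excess), THF, rt → 40 °C; then I2, 0 °C
Reagents that add atoms: iodine II
Why: Hydrozirconation–iodination: syn addition of the Schwartz reagent, equilibration by excess reagent to the less hindered methyl-bearing carbon, and iodinolysis with retention should give the E-iodide that carries the C13=C14 geometry.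

Step 12
Reactants: 13 C9-vinyl compound; 17 (E)-vinyl iodide
Product: 19 coupled enol silane carrying the full C11–C16 chain (13E; C15–OTBDPS), via B-alkyl-9-BBN 18 (not isolated)
Conditions: 9-BBN, THF, rt → 40 °C; then 17, Pd(dppf)Cl2 (10 mol %), AsPh3, Cs2CO3, DMF–H2O, rt
Reagents that add atoms: none
Why: B-alkyl Suzuki–Miyaura coupling: 9-BBN adds anti-Markovnikov to the only monosubstituted alkene (the tetrasubstituted enol silane is inert) and the cross-coupling joins C12 to C13 with retention of the iodide geometry.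

Step 13
Reactants: 19 coupled enol silane
Product: 20 Δ5(10)-6-ketone (tetrasubstituted enone; C8–CH3 cis to C9–CH3)
Conditions: Pd(OAc)2 (1.1 equiv), MeCN, rt → 40 °C
Reagents that add atoms: none
Why: Saegusa–Ito oxidation: the enol silane placed regiospecifically at C5=C6 by the cycloaddition is palladated at C5 and β-hydride elimination of C10–H should give the conjugated C5=C10 enone, which erases C10.

Step 14
Reactants: 20 Δ5(10)-6-ketone
Product: 22 7-hydroxy-Δ5(10)-6-ketone (OH expected trans to C8–CH3), via sodium dienolate 21 (not isolated)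
Conditions: NaHMDS, THF, −78 °C; then 2-(phenylsulfonyl)-3-phenyloxaziridine, −78 °C
Reagents that add atoms: 2-(phenylsulfonyl)-3-phenyloxaziridine O=S(=O)(N1OC1c1ccccc1)c1ccccc1
Why: Kinetic α′-deprotonation of the enone (C7 is its only α-CH position) followed by Davis oxaziridine hydroxylation, a reagent that attacks the enolate but not the trisubstituted C13=C14 alkene.

Step 15
Reactants: 22 7-hydroxy enone
Product: 23 3,7,19-triol (C15–OTBDPS retained)
Conditions: CSA (cat.), MeOH–CH2Cl2, 0 °C → rt
Reagents that add atoms: none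
Why: Acid-catalysed methanolysis of silyl ethers removes the TES and the primary TBS group, whereas the bulkier TBDPS ether is far more stable to acid.

Step 16
Reactants: 23 3,7,19-triol
Product: 24 19-monoacetate (3-OH and 7-OH free)
Conditions: AcCl (1.05 equiv), 2,4,6-collidine, CH2Cl2, −78 °C
Reagents that add atoms: acetyl chloride CC(Cl)=O
Why: Selective acylation of the primary alcohol at low temperature; the C3 carbinol is flanked by quaternary C4 and the C7 carbinol is a hydrogen-bonded secondary α-ketol, so both should react more slowly.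

Step 17
Reactants: 24 19-monoacetate
Product: 26 15-O-TBDPS ether of the target (C3 ketone and C6/C7 diosphenol in place), via triketone tautomer 25 (not isolated)
Conditions: Dess–Martin periodinane (3 equiv), CH2Cl2, 0 °C → rt; then SiO2, Et3N (cat.)
Reagents that add atoms: none
Why: Dess–Martin oxidation of both secondary alcohols in one operation; the C6/C7 1,2-diketone can enolise only toward C8 and should settle as the cross-conjugated diosphenol, erasing C7 and C8, while C4 has no α-hydrogen and the β-acetoxy ketone cannot eliminate.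

Step 18
Reactants: 26 15-O-TBDPS ether of the target
Product: 27 target CNP0512382.1 (4S,9S,13E)
Conditions: HF·pyridine, THF–pyridine, 0 °C → rt
Reagents that add atoms: none
Why: Fluoride-mediated desilylation under mildly acidic conditions should cleave the Si–O bond without touching the acetate, the diosphenol or either quaternary centre.

Compound list
1 | 2-methylcyclohexane-1,3-dione | CC1C(=O)CCCC1=O | starting material
2 | 2-(hydroxymethyl)-2-methylcyclohexane-1,3-dione | CC1(CO)C(=O)CCCC1=O | intermediate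
3 | 2-[(tert-butyldimethylsilyloxy)methyl]-2-methylcyclohexane-1,3-dione | CC1(CO[Si](C)(C)C(C)(C)C)C(=O)CCCC1=O | intermediate
4 | (2S,3S)-2-[(tert-butyldimethylsilyloxy)methyl]-3-hydroxy-2-methylcyclohexan-1-one | CC(C)(C)[Si](C)(C)OC[C@@]1(C)[C@@H](O)CCCC1=O | intermediate
5 | (2S,3S)-2-[(tert-butyldimethylsilyloxy)methyl]-2-methyl-3-(triethylsilyloxy)cyclohexan-1-one | CC(C)(C)[Si](C)(C)OC[C@@]1(C)[C@@H](O[Si](CC)(CC)CC)CCCC1=O | intermediate
6 | potassium enolate of 5 (C5=C10) | CC(C)(C)[Si](C)(C)OC[C@@]1(C)[C@@H](O[Si](CC)(CC)CC)CCC=C1[O-].[K+] | intermediate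
7 | (5S,6S)-enol triflate | CC(C)(C)[Si](C)(C)OC[C@@]1(C)[C@@H](O[Si](CC)(CC)CC)CCC=C1OS(=O)(=O)C(F)(F)F | intermediate
8 | 2-ethoxydiene | CC(C)(C)[Si](C)(C)OC[C@@]1(C)[C@@H](O[Si](CC)(CC)CC)CCC=C1C(=C)OCC | intermediate
9 | methyl enone (1-acetylcyclohexene) | CC(C)(C)[Si](C)(C)OC[C@@]1(C)[C@@H](O[Si](CC)(CC)CC)CCC=C1C(C)=O | intermediate
10 | ring-A 2-silyloxydiene | CC(C)(C)[Si](C)(C)OC[C@@]1(C)[C@@H](O[Si](CC)(CC)CC)CCC=C1C(=C)O[Si](C)(C)C(C)(C)C | intermediate
11 | (E)-2-methylbut-2-enal (tiglaldehyde) | C/C=C(\C)C=O | starting material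
12 | Diels–Alder adduct, bicyclic aldehyde | CC(C)(C)[Si](C)(C)OC[C@@]1(C)[C@@H](O[Si](CC)(CC)CC)CC[C@H]2C1=C(O[Si](C)(C)C(C)(C)C)C[C@H](C)[C@@]2(C)C=O | intermediate
13 | C9-vinyl compound | CC(C)(C)[Si](C)(C)OC[C@@]1(C)[C@@H](O[Si](CC)(CC)CC)CC[C@H]2C1=C(O[Si](C)(C)C(C)(C)C)C[C@H](C)[C@@]2(C)C=C | intermediate
14 | but-2-yn-1-ol | CC#CCO | starting material
15 | (but-2-yn-1-yloxy)(tert-butyl)diphenylsilane | CC#CCO[Si](c1ccccc1)(c1ccccc1)C(C)(C)C | intermediate
16 | (E)-alkenylzirconocene chloride | Cl[Zr](C1C=CC=C1)(C1C=CC=C1)/C(C)=C/CO[Si](c1ccccc1)(c1ccccc1)C(C)(C)C | intermediate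
17 | (E)-tert-butyl[(3-iodobut-2-en-1-yl)oxy]diphenylsilane | I/C(C)=C/CO[Si](c1ccccc1)(c1ccccc1)C(C)(C)C | intermediate
18 | B-alkyl-9-BBN (boron on C12) | CC(C)(C)[Si](C)(C)OC[C@@]1(C)[C@@H](O[Si](CC)(CC)CC)CC[C@H]2C1=C(O[Si](C)(C)C(C)(C)C)C[C@H](C)[C@@]2(C)CCB3C4CCCC3CCC4 | intermediate
19 | coupled enol silane with full side chain | CC(C)(C)[Si](C)(C)OC[C@@]1(C)[C@@H](O[Si](CC)(CC)CC)CC[C@H]2C1=C(O[Si](C)(C)C(C)(C)C)C[C@H](C)[C@@]2(C)CC/C(C)=C/CO[Si](c1ccccc1)(c1ccccc1)C(C)(C)C | intermediate
20 | Δ5(10)-6-ketone | CC(C)(C)[Si](C)(C)OC[C@@]1(C)[C@@H](O[Si](CC)(CC)CC)CCC2=C1C(=O)C[C@H](C)[C@@]2(C)CC/C(C)=C/CO[Si](c1ccccc1)(c1ccccc1)C(C)(C)C | intermediate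
21 | sodium cross-conjugated dienolate of 20 | CC(C)(C)[Si](C)(C)OC[C@@]1(C)[C@@H](O[Si](CC)(CC)CC)CCC2=C1C([O-])=C[C@H](C)[C@@]2(C)CC/C(C)=C/CO[Si](c1ccccc1)(c1ccccc1)C(C)(C)C.[Na+] | intermediate
22 | 7-hydroxy-Δ5(10)-6-ketone | CC(C)(C)[Si](C)(C)OC[C@@]1(C)[C@@H](O[Si](CC)(CC)CC)CCC2=C1C(=O)[C@@H](O)[C@H](C)[C@@]2(C)CC/C(C)=C/CO[Si](c1ccccc1)(c1ccccc1)C(C)(C)C | intermediate
23 | 3,7,19-triol | OC[C@@]1(C)[C@@H](O)CCC2=C1C(=O)[C@@H](O)[C@H](C)[C@@]2(C)CC/C(C)=C/CO[Si](c1ccccc1)(c1ccccc1)C(C)(C)C | intermediate
24 | 19-monoacetate | CC(=O)OC[C@@]1(C)[C@@H](O)CCC2=C1C(=O)[C@@H](O)[C@H](C)[C@@]2(C)CC/C(C)=C/CO[Si](c1ccccc1)(c1ccccc1)C(C)(C)C | intermediate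
25 | 3,6,7-triketone tautomer | CC(=O)OC[C@@]1(C)C(=O)CCC2=C1C(=O)C(=O)[C@H](C)[C@@]2(C)CC/C(C)=C/CO[Si](c1ccccc1)(c1ccccc1)C(C)(C)C | intermediate
26 | 15-O-TBDPS ether of the target | CC(=O)OC[C@@]1(C)C(=O)CCC2=C1C(=O)C(O)=C(C)[C@@]2(C)CC/C(C)=C/CO[Si](c1ccccc1)(c1ccccc1)C(C)(C)C | intermediate
27 | CNP0512382.1 | CC(=O)OC[C@@]1(C)C(=O)CCC2=C1C(=O)C(O)=C(C)[C@@]2(C)CC/C(C)=C/CO | target

Total steps: 18. Longest linear sequence: 16 (steps 1–9 and 12–18).

Steps most likely to fail

**Step 8.**
- Risk: the trisubstituted enal may add too slowly to the hindered diene. Acid-induced desilylation or Mukaiyama-type addition could then take over, and facial control could erode if an exo approach to the open diene face competes with the catalyst.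
- Fallback: it sets out from 10 and returns at 20.
- Methacrolein, a less hindered α-methyl enal, is used as the dienophile with the same catalyst and gives the 8-demethyl adduct F1.
- Wittig methylenation gives the vinyl compound F2. Hydroboration with 9-BBN gives the borane F3, which is coupled in the same flask with 17 to the enol silane F4.
- Saegusa–Ito oxidation gives the enone F5. One-pot dehydrogenation of its kinetic lithium enolate with N-tert-butylbenzenesulfinimidoyl chloride gives the cross-conjugated dienone F6.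
- Lithium dimethylcuprate then adds to the less substituted C7=C8 bond, anti to the C9 side chain, and delivers 20.

**Step 13.**
- Risk: palladation at C5, which lies between quaternary C4 and the C10–C9 bond, and the syn β-hydride elimination may be slow. Protodesilylation to the saturated ketone could then compete.
- Fallback: it sets out from 19 and returns at 20, replacing the syn palladium pathway by an ionic halogenation/anti-elimination sequence.
- N-bromosuccinimide in THF at −78 °C attacks the enol silane much faster than the C13=C14 alkene and gives the tertiary 5-bromo-6-ketone F7.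
- Dehydrobromination of F7 with Li2CO3/LiBr in hot DMF gives 20.

**Step 3.**
- Risk: discrimination between the enantiotopic carbonyls rests on methyl versus CH2OTBS and may be poor. Over-reduction and the retro-aldol lability of 2 and 3 add to the risk.
- Fallback: it sets out from 1 and returns at 5, building C19 by degradation of an allyl group whose dione is a standard substrate for yeast desymmetrisation.
- C-allylation of 1 with allyl bromide in aqueous base gives 2-allyl-2-methylcyclohexane-1,3-dione F8.
- Baker's yeast reduction gives the (2S,3S)-hydroxy ketone F9, and TESOTf gives the silyl ether F10.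
- Ruthenium-hydride-catalysed isomerisation gives the propenyl compound F11.
- Ozonolysis with Me2S work-up gives the keto aldehyde F12. Chemoselective reduction of the aldehyde with LiAlH(OtBu)3 at −78 °C gives the primary alcohol F13, and TBSCl/imidazole gives 5.

Further compounds
F1 | step 8 | 8-demethyl Diels–Alder adduct (from methacrolein) | CC(C)(C)[Si](C)(C)OC[C@@]1(C)[C@@H](O[Si](CC)(CC)CC)CC[C@H]2C1=C(O[Si](C)(C)C(C)(C)C)CC[C@@]2(C)C=O
F2 | step 8 | 8-demethyl C9-vinyl compound | CC(C)(C)[Si](C)(C)OC[C@@]1(C)[C@@H](O[Si](CC)(CC)CC)CC[C@H]2C1=C(O[Si](C)(C)C(C)(C)C)CC[C@@]2(C)C=C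
F3 | step 8 | 8-demethyl B-alkyl-9-BBN | CC(C)(C)[Si](C)(C)OC[C@@]1(C)[C@@H](O[Si](CC)(CC)CC)CC[C@H]2C1=C(O[Si](C)(C)C(C)(C)C)CC[C@@]2(C)CCB3C4CCCC3CCC4
F4 | step 8 | 8-demethyl coupled enol silane | CC(C)(C)[Si](C)(C)OC[C@@]1(C)[C@@H](O[Si](CC)(CC)CC)CC[C@H]2C1=C(O[Si](C)(C)C(C)(C)C)CC[C@@]2(C)CC/C(C)=C/CO[Si](c1ccccc1)(c1ccccc1)C(C)(C)C
F5 | step 8 | 8-demethyl Δ5(10)-6-ketone | CC(C)(C)[Si](C)(C)OC[C@@]1(C)[C@@H](O[Si](CC)(CC)CC)CCC2=C1C(=O)CC[C@@]2(C)CC/C(C)=C/CO[Si](c1ccccc1)(c1ccccc1)C(C)(C)C
F6 | step 8 | 8-demethyl cross-conjugated dienone | CC(C)(C)[Si](C)(C)OC[C@@]1(C)[C@@H](O[Si](CC)(CC)CC)CCC2=C1C(=O)C=C[C@@]2(C)CC/C(C)=C/CO[Si](c1ccccc1)(c1ccccc1)C(C)(C)C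
F7 | step 13 | 5-bromo-6-ketone (Br anti to C10–H) | CC(C)(C)[Si](C)(C)OC[C@@]1(C)[C@@H](O[Si](CC)(CC)CC)CC[C@H]2[C@@]1(Br)C(=O)C[C@H](C)[C@@]2(C)CC/C(C)=C/CO[Si](c1ccccc1)(c1ccccc1)C(C)(C)C
F8 | step 3 | 2-allyl-2-methylcyclohexane-1,3-dione | C=CCC1(C)C(=O)CCCC1=O
F9 | step 3 | (2S,3S)-2-allyl-3-hydroxy-2-methylcyclohexan-1-one | C=CC[C@@]1(C)[C@@H](O)CCCC1=O
F10 | step 3 | (2S,3S)-2-allyl-2-methyl-3-(triethylsilyloxy)cyclohexan-1-one | C=CC[C@@]1(C)[C@@H](O[Si](CC)(CC)CC)CCCC1=O
F11 | step 3 | (E)-propenyl isomer of F10 | C/C=C/[C@@]1(C)[C@@H](O[Si](CC)(CC)CC)CCCC1=O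
F12 | step 3 | keto aldehyde (C19 formyl) | O=C[C@@]1(C)[C@@H](O[Si](CC)(CC)CC)CCCC1=O
F13 | step 3 | 2-(hydroxymethyl)-2-methyl-3-(triethylsilyloxy)cyclohexan-1-one | OC[C@@]1(C)[C@@H](O[Si](CC)(CC)CC)CCCC1=O
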